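At the reading time of 3.0 h, the flasks midnight, autumn and noon stand later than the last earlier reading. In the south-east run, complex with two exchanged reads 4.5 % at 80.0 min and 4.7 % at 120 min, a change within the scatter of 0.5 percentage points. So each flask is reckoned here as a balance, built up one step at a time.

| flask | starting complex | incoming ligand | remark | time |
|---|---|---|---|---|
| south | 0.10 M | 0.52 equiv | run made earlier |  |
| south-east | 0.10 M | 1.8 equiv | run made earlier |  |
| midnight | 0.10 M | 3.00 equiv |  | 3.0 h |
| autumn | 0.10 M | 1.50 equiv |  | 3.0 h |
| noon | 0.10 M | 0.800 equiv |  | 3.0 h |

- south (time / min: complex with two exchanged / %): 12.0: 0; 30.0: 0; 60.0: 1.2; 90.0: 0.9; 120: 1.1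
- south-east (time / min: complex with two exchanged / %): 25.0: 2.7; 50.0: 3.9; 80.0: 4.5; 90.0: 4.5; 120: 4.7

(each reading ± 0.5 percentage points)

- the earlier runs were read with a standard deviation of 0.5 percentage points
- what may be going on: starting complex + incoming ligand <-> leaving ligand + complex with one exchanged; complex with one exchanged + incoming ligand <-> leaving ligand + complex with two exchanged; complex with two exchanged + incoming ligand <-> leaving ligand + complex with three exchanged; complex with two exchanged <-> isomer of the product; 2 incoming ligand -> self-condensation product

* which of these holds the largest part of the starting complex at the end of midnight (complex with one exchanged / complex with three exchanged / complex with two exchanged / starting complex)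
* which of these holds the largest part of the starting complex at the end of autumn (complex with one exchanged / complex with three exchanged / complex with two exchanged / starting complex)
* which of these holds the largest part of the starting complex at the end of noon (complex with one exchanged / complex with three exchanged / complex with two exchanged / starting complex)
* amount of complex with two exchanged at the end of autumn, in percent of the starting complex charged

Take the first exchange by itself, with e the equivalents of incoming ligand and an equilibrium constant of one, an assumption these readings do not test. The balance then gives complex with one exchanged a share of e/(one plus e), and [incoming ligand]/[leaving ligand] equals e. Complex with one exchanged is therefore reckoned at 75.0 % at midnight and 60.0 % at autumn, so in this reckoning it leads in both. At noon it is reckoned at 44.4 %, less than the 55.6 % reckoned for starting complex.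

The second exchange enters as a small correction: [complex with two exchanged]/[complex with one exchanged] is a quotient times [incoming ligand]/[leaving ligand], so its share is the quotient times e squared over (one plus e). The south-east plateau gives 0.0406 for this second-exchange quotient, an apparent equilibrium constant. The south reading gives 0.0618, but its 1.1 % is smaller than the south-east reading and stands closer to the scatter. With the correction, complex with two exchanged at autumn is reckoned at 3.66 %. The third exchange, the isomer of the product and the self-condensation get no term of their own in this reckoning.

The forecast names complex with one exchanged at midnight, complex with one exchanged at autumn and starting complex at noon, puts complex with two exchanged at autumn at 3.8 % (from 3 % to 4.6 %), and states that “The first constant is not fixed by these data”.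

The simulation leaves complex with one exchanged in the lead at midnight, complex with one exchanged at autumn, with 48.6 % against 33.1 % of starting complex, and starting complex at noon. Complex with two exchanged at autumn stands at 3.16 %.

    starting complex + incoming ligand ⇌ leaving ligand + complex with one exchanged (K = 4.50, k = 0.00242 /M/s)
    complex with one exchanged + incoming ligand ⇌ leaving ligand + complex with two exchanged (K = 0.951, k = 8.13 × 10⁻⁴ /M/s)
    complex with two exchanged + incoming ligand ⇌ leaving ligand + complex with three exchanged (K = 0.250, k = 7.98 × 10⁻⁴ /M/s)
    complex with two exchanged ⇌ isomer of the product (K = 15.0, k = 5.18 × 10⁻⁴ /s)
    2 incoming ligand → self-condensation product (k = 3.51 × 10⁻⁴ /M/s)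

The quotient of 0.0406 gave autumn 3.66 % of complex with two exchanged, and that flask holds 3.16 %. The neighbouring flask is autumn with 0.380 equiv of incoming ligand, read at 3.00 h. The reckoning gives it 72.5 % of starting complex and 27.5 % of complex with one exchanged, and that flask holds 71.2 % and 26.9 %. The same quotient puts complex with two exchanged there at 0.425 %, and the neighbouring flask holds 0.336 %.

All runs were generated by integration on assumed constants; the scatter is artificial.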